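## Analysis of the target

Locants used throughout: ring atoms are C1 (the stereocentre) to C14. C3=C4 carries CO2Me on C4, C7=C8 carries CH3 on C8, and C11=C12 carries CH3 on C12. C15(=C16H2) is the first carbon of the 6-methylhepta-1,5-dien-2-yl side chain on C1.

- The target 23 is a monocyclic sesterterpenoid ester, a 14-membered carbocycle with no ring heteroatom. Any ring closure that leaves a hydroxyl or carbonyl group behind therefore costs extra steps.
- The three trisubstituted ring alkenes make three different demands. C3=C4 has its ring carbons trans, so the ester is cis to C2 (Z, the less stable angelate-type enoate). C7=C8 is E and C11=C12 is Z.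
- The only stereocentre is C1 (R), a tertiary allylic carbon bonded to three carbons.
- Its neighbouring alkene ends in C16H2, so no simple 1,3-chirality transfer across C15=C16 can set C1.
- Sensitive points are the 1,5-diene arrays (acid-induced cation–olefin cyclisation), the Z-enoate (isomerisation, deconjugation) and the γ-acidic C2H2 group.
- The feature that invites the strategy is the 1,5-diene C16=C15–C1–C2–C3=C4 whose C4 bears the carboxyl carbon. This is a Cope retron, and its Cope precursor is the Claisen product of an ester between that carboxyl group and a C1 carbinol.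
- The free acid 22 is therefore a constitutional isomer of the 14-membered lactone 18.
- The difficulty is to solve ring closure, three alkene geometries and a lone "hydrocarbon" stereocentre together without functional-group debris.

## Retrosynthetic reasoning

**23 to 22.** Only the O–CH3 bond is cut. The acid is what the key step delivers, and the forward reaction must esterify without touching the Z-enoate.

**22 to 20 (through 21).**
- Bonds: C1–C2 is cut and C4–C16 is reconnected, which is a retro-Cope rearrangement of the 1,5-diene named above.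
- Why here: this is the only all-carbon [3,3] array that contains C1–C2, C3=C4 and C15=C16 together.
- Forward task: move the allyl unit from C4 to C2, create C1, restore C15=C16H2 and place C5 trans to C2.

**20 to 18 (through 19).**
- Bonds: C4–C16 is cut and C1–O is reconnected, a retro-Ireland–Claisen rearrangement.
- Gain: the carbocycle becomes a lactone whose acyl carbon is the ester carbon of the target, so no atom is wasted. The C1 stereocentre becomes a secondary allylic carbinol, the easiest kind of centre to set. The Z-enoate shrinks to a plain vinyl group on C4 whose configuration does not matter.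
- Forward task: carry the C1–O chirality into C4 and back to C1.

**18 to 17.** The acyl C–O bond is cut. Ring closure is thereby moved to a macrolactonisation, the most dependable way to close a 14-membered ring.

**17 to 16 to 13 + 14.** C4–C5 is cut. Deconjugative α-alkylation of the dienediolate of but-2-enoic acid 14 brings in C2, C3, C4 and the carboxyl carbon in one step, already as the 2-vinyl acid. The silyl group of 16 only masks the carbinol.

**13 to 12 to 10.** C6–C7 and C8–CH3 are cut. Syn methylalumination of a terminal alkyne followed by capture with a C2 epoxide fixes the E geometry of C7=C8 by mechanism.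

**10 to 8 to 7.** These are functional-group changes only. The methyl ketone of 8 is the latent alkyne (its methyl carbon becomes C7), and the carbinol of 7 is silylated first.

**7 to 3 + 6.** C1–C15 is cut. A catalytic asymmetric alkenylation that reacts with aldehydes but not ketones joins the whole side chain and sets the carbinol.

**3 to 1 and 6 to 4.**
- The Z geometry of C11=C12 is not made but inherited, by cleaving one of the two ring alkenes of 1. This gives ten carbons with differentiated termini.
- Compound 6 is the kinetic enol triflate of 4.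

## Alternatives that were turned down

**Alternative 1** (the textbook route): cut C3=C4. The forward key step is an intramolecular Z-selective Horner–Wadsworth–Emmons (Still–Gennari type) closure of phosphonate aldehyde A1.
- The ring-closing step makes one bond and one geometry only.
- C1 must be built beforehand by a separate asymmetric C–C bond formation, and C3 must be carried masked through the chain extension.
- Z-selectivity rests on kinetic control at low temperature with a dissociated potassium counter-ion. Those are the conditions under which a high-dilution closure with an α-branched phosphonate is slowest.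
- The route is several steps longer. It is kept only as the fallback.

**Alternative 2:** cut C1–C14. The forward key step is an enantioselective Ireland–Claisen ring contraction of the achiral 18-membered lactone A2 under a stoichiometric chiral boron Lewis acid. This gives acid A3, which is then decarboxylated by a radical method.
- A2 must already hold all three ring alkenes, including the Z-enoate, so the precursor is no simpler than the product.
- Its C2H2 group is doubly allylic and vinylogous to the ester, so it is the most acidic site under amine/boron enolisation.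
- The lactone carbonyl carbon is wasted.
- The C14 radical sits next to C1 and invites a 1,2-alkenyl shift.

**Alternative 3:** cut C3=C4 and C11=C12 together (6 + 8 ring atoms). The chiral pool supplies C1: (R)-limonene A4 is prenylated at its isopropenyl methyl group to (R)-β-bisabolene A5, the ring alkene is cleaved to keto aldehyde A6, and a C8 bis-olefination reagent is stitched in.
- The mapping is attractive, since 15 carbons and C1 come in one step.
- However, the ring alkene of A5 cannot be told from the equally trisubstituted prenyl alkene by any electrophilic oxidant.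
- Olefination of the methyl ketone of A6 has no mechanistic basis for Z selectivity.

Key step: step 11

Assumptions:
- (a) Technical 1 contains the 1,6-dimethyl isomer. Its cleavage products (a dialdehyde and a diketone) are removed by chromatography after step 1.
- (b) C4 is formed as both epimers in 16, 17 and 18. This is of no consequence, because C4 is planarised in step 11.

## Route

Step 1
Reactants: 1 (1Z,5Z)-1,5-dimethylcycloocta-1,5-diene
Product: 3 (4Z)-4-methyl-8-oxonon-4-enal, via ozonide 2 (not isolated)
Conditions: O3 (one equivalent), CH2Cl2, −78 °C; then Me2S, −78 °C to rt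
Reagents that add atoms: ozone, [O-][O+]=O
Why: Ozonolysis of one of two equivalent ring alkenes, stopped at partial conversion; unreacted 1 and the volatile products of double cleavage are easily removed. The surviving alkene keeps the cis ring geometry, which becomes the Z geometry of C11=C12, and the termini emerge differentiated as aldehyde (C1) and methyl ketone (C8).

Step 2
Reactants: 4 6-methylhept-5-en-2-one
Product: 6 6-methylhepta-1,5-dien-2-yl trifluoromethanesulfonate, via lithium enolate 5 (not isolated)
Conditions: LDA, THF, −78 °C; then PhNTf2, −78 °C to rt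
Reagents that add atoms: N-phenylbis(trifluoromethanesulfonimide), O=S(=O)(N(c1ccccc1)S(=O)(=O)C(F)(F)F)C(F)(F)F; lithium diisopropylamide, CC(C)[N-]C(C)C.[Li+] (lithium in 5 only)
Why: Kinetic deprotonation of a methyl ketone takes place at the methyl group, and O-triflation fixes the 1,1-disubstituted alkene C15=C16. The trisubstituted alkene is inert.

Step 3
Reactants: 3 (4Z)-4-methyl-8-oxonon-4-enal; 6 6-methylhepta-1,5-dien-2-yl trifluoromethanesulfonate
Product: 7 (5Z,9R)-9-hydroxy-6,14-dimethyl-10-methylidenepentadeca-5,13-dien-2-one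
Conditions: CrCl2 (cat.), chiral oxazolinyl-anilide sulfonamide ligand (cat., the antipode that gives 9R), Et3N (cat.), NiCl2·(2,9-dimethyl-1,10-phenanthroline) (cat.), Mn, Cp2ZrCl2, LiCl, MeCN, rt
Reagents that add atoms: none
Why: Catalytic asymmetric Nozaki–Hiyama–Kishi alkenylation: nickel activates the C–OTf bond and hands the alkenyl group to chromium, and alkenylchromium reagents add to aldehydes but not to ketones, so C8=O survives. The sulfonamide-bound trivalent chromium differentiates the aldehyde faces and sets the C1 carbinol as R.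

Step 4
Reactants: 7 (5Z,9R)-9-hydroxy-6,14-dimethyl-10-methylidenepentadeca-5,13-dien-2-one
Product: 8 (5Z,9R)-9-[(tert-butyldimethylsilyl)oxy]-6,14-dimethyl-10-methylidenepentadeca-5,13-dien-2-one
Conditions: TBSCl, imidazole, DMF, rt
Reagents that add atoms: tert-butyldimethylsilyl chloride, CC(C)(C)[Si](C)(C)Cl
Why: Standard silylation; the ether withstands the strong bases and the aluminium reagent of steps 5, 6 and 8. The stereocentre is not touched.

Step 5
Reactants: 8 (5Z,9R)-9-[(tert-butyldimethylsilyl)oxy]-6,14-dimethyl-10-methylidenepentadeca-5,13-dien-2-one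
Product: 10 (5Z,9R)-9-[(tert-butyldimethylsilyl)oxy]-6,14-dimethyl-10-methylidenepentadeca-5,13-dien-1-yne, via enol phosphate 9 (not isolated)
Conditions: LDA (1 equiv), THF, −78 °C; ClP(O)(OEt)2, to rt; then LDA (2.3 equiv), −78 °C to rt; H2O
Reagents that add atoms: diethyl chlorophosphate, CCOP(=O)(Cl)OCC (atoms in 9 only)
Why: Methyl ketone to terminal alkyne by kinetic enol phosphate formation and base-induced elimination; the former methyl carbon becomes C7. No other acidic or electrophilic site is present.

Step 6
Reactants: 10 (5Z,9R)-9-[(tert-butyldimethylsilyl)oxy]-6,14-dimethyl-10-methylidenepentadeca-5,13-dien-1-yne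
Product: 12 (3E,7Z,11R)-11-[(tert-butyldimethylsilyl)oxy]-4,8,16-trimethyl-12-methylideneheptadeca-3,7,15-trien-1-ol, via alkenylalane 11 (not isolated)
Conditions: Me3Al, Cp2ZrCl2 (cat.), CH2Cl2, 0 °C to rt; volatiles removed; n-BuLi, hexane/THF, −78 to 0 °C; oxirane, to rt; aqueous work-up
Reagents that add atoms: trimethylaluminium, C[Al](C)C; oxirane, C1CO1
Why: Negishi carboalumination adds CH3 (to C8) and Al (to C7) syn and regioselectively, which fixes C7=C8 as E by mechanism. The derived alanate opens the epoxide with retention of the alkene geometry and brings in C6 and C5; di- and trisubstituted alkenes and the silyl ether are not attacked.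

Step 7
Reactants: 12 (3E,7Z,11R)-11-[(tert-butyldimethylsilyl)oxy]-4,8,16-trimethyl-12-methylideneheptadeca-3,7,15-trien-1-ol
Product: 13 (3E,7Z,11R)-11-[(tert-butyldimethylsilyl)oxy]-1-iodo-4,8,16-trimethyl-12-methylideneheptadeca-3,7,15-triene
Conditions: I2, PPh3, imidazole, CH2Cl2, 0 °C
Reagents that add atoms: iodine, II
Why: Appel-type iodination of a primary alcohol under buffered conditions; alkenes and the silyl ether are untouched.

Step 8
Reactants: 13 (3E,7Z,11R)-11-[(tert-butyldimethylsilyl)oxy]-1-iodo-4,8,16-trimethyl-12-methylideneheptadeca-3,7,15-triene; 14 (E)-but-2-enoic acid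
Product: 16 (5E,9Z,13R)-13-[(tert-butyldimethylsilyl)oxy]-2-ethenyl-6,10,18-trimethyl-14-methylidenenonadeca-5,9,17-trienoic acid (both C2 epimers), via dilithium dienediolate 15 (not isolated)
Conditions: 14, LDA (2.2 equiv), THF, −78 to 0 °C; DMPU, then 13, 0 °C to rt; then 1 M HCl
Reagents that add atoms: lithium diisopropylamide, CC(C)[N-]C(C)C.[Li+] (lithium in 15 only)
Why: Deconjugative alkylation: lithium dienediolates of 2-alkenoic acids react with alkyl halides at the α-carbon, which forms C4–C5 and leaves C2=C3 as a vinyl group. The new centre C4 need not be controlled.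

Step 9
Reactants: 16 (5E,9Z,13R)-13-[(tert-butyldimethylsilyl)oxy]-2-ethenyl-6,10,18-trimethyl-14-methylidenenonadeca-5,9,17-trienoic acid
Product: 17 (5E,9Z,13R)-2-ethenyl-13-hydroxy-6,10,18-trimethyl-14-methylidenenonadeca-5,9,17-trienoic acid
Conditions: HF·pyridine, pyridine, THF, 0 °C to rt
Reagents that add atoms: none
Why: Buffered fluoride cleavage of the secondary silyl ether; the medium is too weakly acidic to protonate the trisubstituted alkenes or to ionise the allylic alcohol.

Step 10
Reactants: 17 (5E,9Z,13R)-2-ethenyl-13-hydroxy-6,10,18-trimethyl-14-methylidenenonadeca-5,9,17-trienoic acid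
Product: 18 (6E,10Z,14R)-3-ethenyl-7,11-dimethyl-14-(6-methylhepta-1,5-dien-2-yl)-1-oxacyclotetradeca-6,10-dien-2-one (both C3 epimers)
Conditions: 2-methyl-6-nitrobenzoic anhydride, DMAP, CH2Cl2, rt, slow addition of 17 (high dilution)
Reagents that add atoms: none
Why: Shiina macrolactonisation activates the acid, so the carbinol is acylated with retention at C1. Epimerisation at C4 or partial shift of the vinyl group into conjugation is harmless, because all these isomers give the same enolate in step 11.

Step 11
Reactants: 18 (6E,10Z,14R)-3-ethenyl-7,11-dimethyl-14-(6-methylhepta-1,5-dien-2-yl)-1-oxacyclotetradeca-6,10-dien-2-one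
Product: 22 (1Z,4R,7Z,11E)-7,11-dimethyl-4-(6-methylhepta-1,5-dien-2-yl)cyclotetradeca-1,7,11-triene-1-carboxylic acid, via silyl ketene acetal 19 (not isolated), via ring-transposed silyl ester 20 (not isolated), via conjugated silyl ester 21 (not isolated)
Conditions: LDA, THF/DMPU, −78 °C; TBSCl, −78 °C to rt; solvent changed to toluene, 80 °C, then 150 °C (sealed vessel); then AcOH/THF/H2O, rt
Reagents that add atoms: tert-butyldimethylsilyl chloride, CC(C)(C)[Si](C)(C)Cl (silyl group in 19, 20 and 21 only)
Why: LDA in THF/DMPU removes the C4 proton (both C4 epimers of 18, and any conjugated 2-ethylidene isomer from step 10, funnel into one extended enolate) and O-silylation gives 19, in which ring carbon C5 is cis to OTBS and trans to the ring oxygen, the geometry expected from an open, DMPU-solvated deprotonation and from the antiperiplanar C5–C4–C(=O)–O torsion of a large-ring lactone. An Ireland–Claisen [3,3] shift then breaks C1–O and forms C4–C16, so that the ring oxygen and the acyl carbon leave the 14-membered ring and C16 and C15 enter it (20), and a Cope [3,3] shift of the 1,5-diene C2=C3–C4–C16–C15=C1 breaks C4–C16 and forms C1–C2, so that C15 and C16 leave the ring again and C2 and C3 enter it (21), driven by conjugation of C3=C4 with the ester and by loss of the quaternary centre. The closest known reaction types are the Claisen rearrangement of lactone silyl ketene acetals that carry an alkenyl group on the carbinol carbon, and the ester dienolate Claisen/Cope sequence, the aliphatic counterpart of the para-Claisen rearrangement. Neither ring is closed by an end-to-end encounter: each is formed by a six-centre transposition inside a ring that already exists (14 to 14 to 14 atoms, transition states of the bicyclo[10.2.2] type). Both shifts should run through chairs in which the ten-atom tether C5–C14 is equatorial on C4 and axial on C1, the only 1,4-bridging mode that keeps OTBS, the vinyl group and the homoprenyl chain largely clear of the ring interior, while boats are penalised by eclipsing of OTBS with the homoprenyl group in the first shift and by the intrinsic chair preference in the second. In this topology the (R)-C1–O centre is translated into (S)-C4 and a (Z)-C15=C1 bond in 20, and from there into a C1–C2 bond on the face of C1 opposite to the oxygen that left, which is R in 21. The equatorial C5 ends trans to C2, which is the required C3=C4 geometry with the carboxyl group cis to C2, and C15=C16H2 is regenerated. The step needs control of the ketene acetal geometry and of the chair topology; an error in the former should end in the C3=C4 geometric isomer with the same C1 configuration and not in the enantiomer, so the tether protects the single stereocentre.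

Step 12
Reactants: 22 (1Z,4R,7Z,11E)-7,11-dimethyl-4-(6-methylhepta-1,5-dien-2-yl)cyclotetradeca-1,7,11-triene-1-carboxylic acid
Product: 23 methyl (1Z,4R,7Z,11E)-7,11-dimethyl-4-(6-methylhepta-1,5-dien-2-yl)cyclotetradeca-1,7,11-triene-1-carboxylate (target)
Conditions: MeI, K2CO3, DMF, rt
Reagents that add atoms: iodomethane, CI
Why: O-alkylation of the carboxylate takes place away from the alkene, so the Z-enoate and C1 are not at risk; K2CO3 is too weak to deprotonate C2 or C5.

## Compound list

1 | (1Z,5Z)-1,5-dimethylcycloocta-1,5-diene | C/C1=C/CC/C(C)=C\CC1 | starting material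
2 | 1,5-dimethyl-9,10,11-trioxabicyclo[6.2.1]undec-4-ene (ozonide, racemic) | CC12CC/C=C(/C)CCC(OO1)O2 | intermediate
3 | (4Z)-4-methyl-8-oxonon-4-enal | CC(=O)CC/C=C(/C)CCC=O | intermediate
4 | 6-methylhept-5-en-2-one | CC(=O)CCC=C(C)C | starting material
5 | lithium 6-methylhepta-1,5-dien-2-olate | C=C([O-])CCC=C(C)C.[Li+] | intermediate
6 | 6-methylhepta-1,5-dien-2-yl trifluoromethanesulfonate | C=C(CCC=C(C)C)OS(=O)(=O)C(F)(F)F | intermediate
7 | (5Z,9R)-9-hydroxy-6,14-dimethyl-10-methylidenepentadeca-5,13-dien-2-one | C=C(CCC=C(C)C)[C@H](O)CC/C(C)=C\CCC(C)=O | intermediate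
8 | (5Z,9R)-9-[(tert-butyldimethylsilyl)oxy]-6,14-dimethyl-10-methylidenepentadeca-5,13-dien-2-one | C=C(CCC=C(C)C)[C@H](O[Si](C)(C)C(C)(C)C)CC/C(C)=C\CCC(C)=O | intermediate
9 | diethyl (5Z,9R)-9-[(tert-butyldimethylsilyl)oxy]-6,14-dimethyl-10-methylidenepentadeca-1,5,13-trien-2-yl phosphate | C=C(CCC=C(C)C)[C@H](O[Si](C)(C)C(C)(C)C)CC/C(C)=C\CCC(=C)OP(=O)(OCC)OCC | intermediate
10 | (5Z,9R)-9-[(tert-butyldimethylsilyl)oxy]-6,14-dimethyl-10-methylidenepentadeca-5,13-dien-1-yne | C=C(CCC=C(C)C)[C@H](O[Si](C)(C)C(C)(C)C)CC/C(C)=C\CCC#C | intermediate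
11 | {(1E,5Z,9R)-9-[(tert-butyldimethylsilyl)oxy]-2,6,14-trimethyl-10-methylidenepentadeca-1,5,13-trien-1-yl}dimethylalane | C=C(CCC=C(C)C)[C@H](O[Si](C)(C)C(C)(C)C)CC/C(C)=C\CC/C(C)=C/[Al](C)C | intermediate
12 | (3E,7Z,11R)-11-[(tert-butyldimethylsilyl)oxy]-4,8,16-trimethyl-12-methylideneheptadeca-3,7,15-trien-1-ol | C=C(CCC=C(C)C)[C@H](O[Si](C)(C)C(C)(C)C)CC/C(C)=C\CC/C(C)=C/CCO | intermediate
13 | (3E,7Z,11R)-11-[(tert-butyldimethylsilyl)oxy]-1-iodo-4,8,16-trimethyl-12-methylideneheptadeca-3,7,15-triene | C=C(CCC=C(C)C)[C@H](O[Si](C)(C)C(C)(C)C)CC/C(C)=C\CC/C(C)=C/CCI | intermediate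
14 | (E)-but-2-enoic acid | C/C=C/C(=O)O | starting material
15 | dilithium buta-1,3-diene-1,1-diolate | C=CC=C([O-])[O-].[Li+].[Li+] | intermediate
16 | (5E,9Z,13R)-13-[(tert-butyldimethylsilyl)oxy]-2-ethenyl-6,10,18-trimethyl-14-methylidenenonadeca-5,9,17-trienoic acid (both C2 epimers) | C=C(CCC=C(C)C)[C@H](O[Si](C)(C)C(C)(C)C)CC/C(C)=C\CC/C(C)=C/CCC(C=C)C(=O)O | intermediate
17 | (5E,9Z,13R)-2-ethenyl-13-hydroxy-6,10,18-trimethyl-14-methylidenenonadeca-5,9,17-trienoic acid (both C2 epimers) | C=C(CCC=C(C)C)[C@H](O)CC/C(C)=C\CC/C(C)=C/CCC(C=C)C(=O)O | intermediate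
18 | (6E,10Z,14R)-3-ethenyl-7,11-dimethyl-14-(6-methylhepta-1,5-dien-2-yl)-1-oxacyclotetradeca-6,10-dien-2-one (both C3 epimers) | C=C(CCC=C(C)C)[C@H]1CC/C(C)=C\CC/C(C)=C/CCC(C=C)C(=O)O1 | intermediate
19 | (2E,6E,10Z,14R)-2-[(tert-butyldimethylsilyl)oxy]-3-ethenyl-7,11-dimethyl-14-(6-methylhepta-1,5-dien-2-yl)-1-oxacyclotetradeca-2,6,10-triene | C=C(CCC=C(C)C)[C@H]1CC/C(C)=C\CC/C(C)=C/CC/C(C=C)=C(\O[Si](C)(C)C(C)(C)C)O1 | intermediate
20 | tert-butyldimethylsilyl (1S,3Z,7Z,11E)-1-ethenyl-7,11-dimethyl-3-(4-methylpent-3-en-1-yl)cyclotetradeca-3,7,11-triene-1-carboxylate | C=C[C@@]1(C(=O)O[Si](C)(C)C(C)(C)C)C/C(CCC=C(C)C)=C\CC/C(C)=C\CC/C(C)=C/CC1 | intermediate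
21 | tert-butyldimethylsilyl (1Z,4R,7Z,11E)-7,11-dimethyl-4-(6-methylhepta-1,5-dien-2-yl)cyclotetradeca-1,7,11-triene-1-carboxylate | C=C(CCC=C(C)C)[C@H]1C/C=C(\C(=O)O[Si](C)(C)C(C)(C)C)CC/C=C(\C)CC/C=C(/C)CC1 | intermediate
22 | (1Z,4R,7Z,11E)-7,11-dimethyl-4-(6-methylhepta-1,5-dien-2-yl)cyclotetradeca-1,7,11-triene-1-carboxylic acid | C=C(CCC=C(C)C)[C@H]1C/C=C(\C(=O)O)CC/C=C(\C)CC/C=C(/C)CC1 | intermediate
23 | methyl (1Z,4R,7Z,11E)-7,11-dimethyl-4-(6-methylhepta-1,5-dien-2-yl)cyclotetradeca-1,7,11-triene-1-carboxylate | C=C(CCC=C(C)C)[C@H]1C/C=C(\C(=O)OC)CC/C=C(\C)CC/C=C(/C)CC1 | target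

## Step count and least certain steps

Total step count: 12. Longest linear sequence: 11 steps (1 to 23 through steps 1 and 3 to 12); step 2 is the only side branch.

**Step 11 (key step).** Three processes are most likely to go wrong.
- The first shift may leak through the ketene acetal of opposite geometry or through a boat, which would end in the wrong C3=C4 geometry.
- The Cope shift may pass through a diaxially bridged chair, which would invert C1 and the C3=C4 geometry.
- The silyl ester may decompose thermally before the Cope shift is complete, because bridging by the tether raises both barriers above those of open-chain models.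

The fallback gives up the O-to-C relay. It sets C1 by a catalytic asymmetric conjugate alkenylation and closes the ring by the Z-selective olefination of Alternative 1. It sets out from 3 and 6 and comes back at 23. Aldehyde-selective Wittig reaction of 3 with (triphenylphosphoranylidene)acetaldehyde gives the dienal F1, and Miyaura borylation of 6 (B2pin2, PdCl2(PPh3)2, PPh3, KOPh) gives the alkenylboronate F2. Rhodium-catalysed asymmetric 1,4-addition of F2 to F1 ([RhCl(C2H4)2]2, chiral diene ligand, KOH, dioxane/H2O) gives the keto aldehyde F3 with C1 in place. NaBH4 at −78 °C reduces only the aldehyde to the keto alcohol F4, and TBSCl gives the silyl ether F5. The operations of steps 5 to 7 then lead through the enol phosphate F6, the alkyne F7, the alkenylalane F8 and the homoallylic alcohol F9 to the iodide F10. Alkylation of the sodium salt of methyl bis(2,2,2-trifluoroethyl)phosphonoacetate with F10 gives the phosphonate F11. HF·pyridine gives the primary alcohol F12, Dess–Martin oxidation gives the phosphonate aldehyde A1, and KHMDS/18-crown-6 in THF under high dilution closes C3=C4 to 23.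

**Step 10.** Oligomerisation may compete with ring closure. Loss of the acidic α-proton from the activated 2-vinyl acid gives a vinylketene, which can dimerise before the hindered secondary carbinol captures it.

The fallback closes the same ring by C–C instead of C–O bond formation and by-passes steps 8 to 10. It sets out from 13 and comes back at 19. HF·pyridine gives the iodo alcohol F18, and esterification with diethylphosphonoacetic acid (DCC, DMAP) gives the phosphonoacetate F19. Cs2CO3 in MeCN under high dilution alkylates the stabilised carbanion intramolecularly to the macrocyclic phosphono lactone F20. Horner–Wadsworth–Emmons reaction with acetaldehyde gives the 2-ethylidene lactone F21. γ-Deprotonation of F21 (LDA, THF/DMPU) and silylation deliver 19.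

**Step 8.** E2 elimination of the homoallylic iodide by the strongly basic dienediolate, and competing γ-alkylation, are the likely losses.

The fallback uses a soft carbanion and builds the unsaturation afterwards. It sets out from 13 and comes back at 16. Alkylation of the sodium salt of triethyl phosphonoacetate gives the phosphono ester F15. Horner–Wadsworth–Emmons reaction with acetaldehyde gives the 2-ethylidene ester F16 (its alkene geometry is irrelevant), and LiOH gives the 2-ethylidene acid F17. Double deprotonation (LDA, THF/DMPU) and kinetic α-protonation with AcOH at −78 °C deconjugate F17 to 16.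

**Step 3.** Facial selectivity may be insufficient with an unbranched aliphatic aldehyde, and activation of the enol triflate by nickel may be slow. Low conversion or low enantiopurity would then be carried through to 23.

The fallback replaces asymmetric catalysis by resolution. It sets out from 3 and 6 and comes back at 7. Coupling with stoichiometric CrCl2 and catalytic NiCl2 in DMF gives the racemic alcohol F13. An acylative kinetic resolution (chiral amidine acyl-transfer catalyst, propionic anhydride, i-Pr2NEt) converts the S enantiomer into the propionate F14 and leaves 7.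

## Further compounds

F1 | step 11 | (2E,6Z)-6-methyl-10-oxoundeca-2,6-dienal | O=C/C=C/CC/C(C)=C\CCC(C)=O
F2 | step 11 | 4,4,5,5-tetramethyl-2-(6-methylhepta-1,5-dien-2-yl)-1,3,2-dioxaborolane | C=C(CCC=C(C)C)B1OC(C)(C)C(C)(C)O1
F3 | step 11 | (3R,6Z)-6-methyl-3-(6-methylhepta-1,5-dien-2-yl)-10-oxoundec-6-enal | C=C(CCC=C(C)C)[C@@H](CC=O)CC/C(C)=C\CCC(C)=O
F4 | step 11 | (5Z,9R)-11-hydroxy-6-methyl-9-(6-methylhepta-1,5-dien-2-yl)undec-5-en-2-one | C=C(CCC=C(C)C)[C@@H](CCO)CC/C(C)=C\CCC(C)=O
F5 | step 11 | (5Z,9R)-11-[(tert-butyldimethylsilyl)oxy]-6-methyl-9-(6-methylhepta-1,5-dien-2-yl)undec-5-en-2-one | C=C(CCC=C(C)C)[C@@H](CCO[Si](C)(C)C(C)(C)C)CC/C(C)=C\CCC(C)=O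
F6 | step 11 | diethyl (5Z,9R)-11-[(tert-butyldimethylsilyl)oxy]-6-methyl-9-(6-methylhepta-1,5-dien-2-yl)undeca-1,5-dien-2-yl phosphate | C=C(CCC=C(C)C)[C@@H](CCO[Si](C)(C)C(C)(C)C)CC/C(C)=C\CCC(=C)OP(=O)(OCC)OCC
F7 | step 11 | (5Z,9R)-11-[(tert-butyldimethylsilyl)oxy]-6-methyl-9-(6-methylhepta-1,5-dien-2-yl)undec-5-en-1-yne | C=C(CCC=C(C)C)[C@@H](CCO[Si](C)(C)C(C)(C)C)CC/C(C)=C\CCC#C
F8 | step 11 | {(1E,5Z,9R)-11-[(tert-butyldimethylsilyl)oxy]-2,6-dimethyl-9-(6-methylhepta-1,5-dien-2-yl)undeca-1,5-dien-1-yl}dimethylalane | C=C(CCC=C(C)C)[C@@H](CCO[Si](C)(C)C(C)(C)C)CC/C(C)=C\CC/C(C)=C/[Al](C)C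
F9 | step 11 | (3E,7Z,11R)-13-[(tert-butyldimethylsilyl)oxy]-4,8-dimethyl-11-(6-methylhepta-1,5-dien-2-yl)trideca-3,7-dien-1-ol | C=C(CCC=C(C)C)[C@@H](CCO[Si](C)(C)C(C)(C)C)CC/C(C)=C\CC/C(C)=C/CCO
F10 | step 11 | (3E,7Z,11R)-13-[(tert-butyldimethylsilyl)oxy]-1-iodo-4,8-dimethyl-11-(6-methylhepta-1,5-dien-2-yl)trideca-3,7-diene | C=C(CCC=C(C)C)[C@@H](CCO[Si](C)(C)C(C)(C)C)CC/C(C)=C\CC/C(C)=C/CCI
F11 | step 11 | methyl (5E,9Z,13R)-2-[bis(2,2,2-trifluoroethoxy)phosphoryl]-15-[(tert-butyldimethylsilyl)oxy]-6,10-dimethyl-13-(6-methylhepta-1,5-dien-2-yl)pentadeca-5,9-dienoate | C=C(CCC=C(C)C)[C@@H](CCO[Si](C)(C)C(C)(C)C)CC/C(C)=C\CC/C(C)=C/CCC(C(=O)OC)P(=O)(OCC(F)(F)F)OCC(F)(F)F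
F12 | step 11 | methyl (5E,9Z,13R)-2-[bis(2,2,2-trifluoroethoxy)phosphoryl]-15-hydroxy-6,10-dimethyl-13-(6-methylhepta-1,5-dien-2-yl)pentadeca-5,9-dienoate | C=C(CCC=C(C)C)[C@@H](CCO)CC/C(C)=C\CC/C(C)=C/CCC(C(=O)OC)P(=O)(OCC(F)(F)F)OCC(F)(F)F
F13 | step 3 | (5Z)-9-hydroxy-6,14-dimethyl-10-methylidenepentadeca-5,13-dien-2-one (racemic) | C=C(CCC=C(C)C)C(O)CC/C(C)=C\CCC(C)=O
F14 | step 3 | (5Z,9S)-6,14-dimethyl-10-methylidene-2-oxopentadeca-5,13-dien-9-yl propanoate | C=C(CCC=C(C)C)[C@@H](OC(=O)CC)CC/C(C)=C\CCC(C)=O
F15 | step 8 | ethyl (5E,9Z,13R)-13-[(tert-butyldimethylsilyl)oxy]-2-(diethoxyphosphoryl)-6,10,18-trimethyl-14-methylidenenonadeca-5,9,17-trienoate | C=C(CCC=C(C)C)[C@H](O[Si](C)(C)C(C)(C)C)CC/C(C)=C\CC/C(C)=C/CCC(C(=O)OCC)P(=O)(OCC)OCC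
F16 | step 8 | ethyl (5E,9Z,13R)-13-[(tert-butyldimethylsilyl)oxy]-2-ethylidene-6,10,18-trimethyl-14-methylidenenonadeca-5,9,17-trienoate (ethylidene geometry not controlled) | C=C(CCC=C(C)C)[C@H](O[Si](C)(C)C(C)(C)C)CC/C(C)=C\CC/C(C)=C/CCC(=CC)C(=O)OCC
F17 | step 8 | (5E,9Z,13R)-13-[(tert-butyldimethylsilyl)oxy]-2-ethylidene-6,10,18-trimethyl-14-methylidenenonadeca-5,9,17-trienoic acid (ethylidene geometry not controlled) | C=C(CCC=C(C)C)[C@H](O[Si](C)(C)C(C)(C)C)CC/C(C)=C\CC/C(C)=C/CCC(=CC)C(=O)O
F18 | step 10 | (7R,10Z,14E)-17-iodo-2,10,14-trimethyl-6-methylideneheptadeca-2,10,14-trien-7-ol | C=C(CCC=C(C)C)[C@H](O)CC/C(C)=C\CC/C(C)=C/CCI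
F19 | step 10 | (7R,10Z,14E)-17-iodo-2,10,14-trimethyl-6-methylideneheptadeca-2,10,14-trien-7-yl 2-(diethoxyphosphoryl)acetate | C=C(CCC=C(C)C)[C@H](OC(=O)CP(=O)(OCC)OCC)CC/C(C)=C\CC/C(C)=C/CCI
F20 | step 10 | diethyl [(6E,10Z,14R)-7,11-dimethyl-14-(6-methylhepta-1,5-dien-2-yl)-2-oxo-1-oxacyclotetradeca-6,10-dien-3-yl]phosphonate (both C3 epimers) | C=C(CCC=C(C)C)[C@H]1CC/C(C)=C\CC/C(C)=C/CCC(P(=O)(OCC)OCC)C(=O)O1
F21 | step 10 | (6E,10Z,14R)-3-ethylidene-7,11-dimethyl-14-(6-methylhepta-1,5-dien-2-yl)-1-oxacyclotetradeca-6,10-dien-2-one (ethylidene geometry not controlled) | C=C(CCC=C(C)C)[C@H]1CC/C(C)=C\CC/C(C)=C/CCC(=CC)C(=O)O1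
A1 | alternative 1 | methyl (5E,9Z,13R)-2-[bis(2,2,2-trifluoroethoxy)phosphoryl]-6,10-dimethyl-13-(6-methylhepta-1,5-dien-2-yl)-15-oxopentadeca-5,9-dienoate | C=C(CCC=C(C)C)[C@@H](CC=O)CC/C(C)=C\CC/C(C)=C/CCC(C(=O)OC)P(=O)(OCC(F)(F)F)OCC(F)(F)F
A2 | alternative 2 | achiral 18-membered lactone, methyl (3E,6Z,10E,14Z)-10,14-dimethyl-3-(4-methylpent-3-en-1-yl)-18-oxo-1-oxacyclooctadeca-3,6,10,14-tetraene-7-carboxylate | O=C1CC/C(C)=C\CC/C(C)=C/CC/C(C(=O)OC)=C/C/C=C(CCC=C(C)C)/CO1
A3 | alternative 2 | 14-carboxy derivative of 23 (C1 as in 23, C14 not specified) | C=C(CCC=C(C)C)[C@H]1C/C=C(\C(=O)OC)CC/C=C(\C)CC/C=C(/C)CC1C(=O)O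
A4 | alternative 3 | (R)-limonene | C=C(C)[C@H]1CC=C(C)CC1
A5 | alternative 3 | (R)-β-bisabolene | C=C(CCC=C(C)C)[C@H]1CC=C(C)CC1
A6 | alternative 3 | (3R)-3-(6-methylhepta-1,5-dien-2-yl)-6-oxoheptanal | C=C(CCC=C(C)C)[C@@H](CC=O)CCC(C)=O
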